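**Plan**

1. Target 19 is (2R)-5,7-dihydroxy-2-[4-hydroxy-3,5-bis(3-methylbut-2-enyl)phenyl]-6-(3-methylbut-2-enyl)chroman-4-one; flavanone numbering is used (ring A = benzo ring, ring B = 2-aryl group, ring C = pyranone).
2. Enabling feature: ring C holds the aryl alkyl ether bond O1–C8a. C8a is the ring A carbon next to C4a, meta to O5 and O7 and para to the C6 prenyl group. A bromine there (the bromine of 5-bromoresorcinol) fixes the 6-prenyl pattern and is the handle for closing ring C with the C2 hydroxyl.
3. Retrosynthetic cuts, in order: phenol and C4 ketone unmasking; O1–C8a (palladium C–O coupling); C2 carbinol back to a ketone; C3–C4 (aldol); C4a–CHO; the three aryl–prenyl bonds.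
4. Forward: ring A aldehyde 8 (four steps from 5-bromoresorcinol) and ring B methyl ketone 11 (two steps from 4-hydroxyacetophenone) are joined by an aldol addition, the aldol hydroxyl is silylated, and ring C, the only ring made, is closed last.
5. Stereochemistry: C2, the only stereocentre of the target, is set by catalyst-controlled CBS reduction (step 9) and carried with retention through the ring closure. The C4 carbinol is racemic throughout and ends as the ketone.

Key step: step 10

Remark on the chemistry: in the oxazaborolidine reduction the ring B aryl group is assumed to act as the large substituent, as in acetophenone-type ketones, so that the (S)-configured catalyst gives the (1R)-carbinol in both C3-epimeric series.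

**Route**

Step 1
Reactants: 1 5-bromoresorcinol (5-bromobenzene-1,3-diol)
Product: 2 5-bromo-2-iodobenzene-1,3-diol
Conditions: I2 (1.05 equiv), NaHCO3 (1.1 equiv), H2O/THF, 0 °C → rt
Reagents that add atoms: iodine, II
Why: Electrophilic aromatic iodination under the aqueous hydrogencarbonate conditions known to place iodine on the carbon between the two hydroxyls of resorcinol and its 5-substituted congeners, the other activated positions being crowded by the bromine.

Step 2
Reactants: 2 5-bromo-2-iodobenzene-1,3-diol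
Product: 3 5-bromo-2-iodo-1,3-bis(methoxymethoxy)benzene
Conditions: NaH (2.4 equiv), MOMCl (2.4 equiv), DMF, 0 °C → rt
Reagents that add atoms: chloromethyl methyl ether (MOMCl), COCCl
Why: Williamson O-alkylation of both phenoxides with MOMCl, which masks the phenols and later assists metalation at the neighbouring carbons.

Step 3
Reactants: 3 5-bromo-2-iodo-1,3-bis(methoxymethoxy)benzene; 4 1-bromo-3-methylbut-2-ene (prenyl bromide)
Product: 6 5-bromo-1,3-bis(methoxymethoxy)-2-(3-methylbut-2-enyl)benzene, via arylmagnesium chloride 5 (not isolated)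
Conditions: i-PrMgCl·LiCl (1.1 equiv), THF, −20 °C; then CuBr·SMe2 (20 mol %), 4 (1.3 equiv), −20 °C → rt
Reagents that add atoms: none
Why: Iodine–magnesium exchange with the turbo-Grignard reagent should be far faster at the C–I bond flanked by two chelating MOM ethers than at the C–Br bond, and the copper-catalysed SN2 allylation of the aryl Grignard at the primary carbon of prenyl bromide parallels the known prenylation of metalated resorcinol bis-MOM ethers.

Step 4
Reactants: 6 5-bromo-1,3-bis(methoxymethoxy)-2-(3-methylbut-2-enyl)benzene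
Product: 8 6-bromo-2,4-bis(methoxymethoxy)-3-(3-methylbut-2-enyl)benzaldehyde, via ortho-bromoaryllithium 7 (not isolated)
Conditions: LiN(iPr)2 (1.1 equiv), THF, −78 °C; then DMF (2 equiv), −78 → −40 °C; H2O
Reagents that add atoms: N,N-dimethylformamide, CN(C)C=O
Why: Directed ortho-lithiation by the amide base (deprotonation, not bromine–lithium exchange) removes one of the two equivalent ring protons flanked by bromine and a MOM ether, as with 3-bromoanisole, and the aryllithium, stable towards LiBr loss at −78 °C, is formylated by DMF.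

Step 5
Reactants: 9 4-hydroxyacetophenone; 4 1-bromo-3-methylbut-2-ene
Product: 10 1-[4-hydroxy-3,5-bis(3-methylbut-2-enyl)phenyl]ethanone
Conditions: 4 (2.5 equiv), KOH (10 % aq), 0 °C → rt
Reagents that add atoms: none
Why: C-alkylation of the ambident phenoxide in water, where the solvated oxygen is a poor nucleophile, is a known if modest-yielding ortho-prenylation of 4-acylphenols, and with the para position blocked both ortho carbons are alkylated.

Step 6
Reactants: 10 1-[4-hydroxy-3,5-bis(3-methylbut-2-enyl)phenyl]ethanone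
Product: 11 1-[4-(methoxymethoxy)-3,5-bis(3-methylbut-2-enyl)phenyl]ethanone
Conditions: MOMCl (1.5 equiv), i-Pr2NEt (2 equiv), CH2Cl2, 0 °C → rt
Reagents that add atoms: chloromethyl methyl ether (MOMCl), COCCl
Why: O-alkylation of the acidic 4-acylphenol with MOMCl and a hindered amine base, which leaves the methyl ketone untouched for the enolisation that follows.

Step 7
Reactants: 11 1-[4-(methoxymethoxy)-3,5-bis(3-methylbut-2-enyl)phenyl]ethanone; 8 6-bromo-2,4-bis(methoxymethoxy)-3-(3-methylbut-2-enyl)benzaldehyde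
Product: 13 3-[6-bromo-2,4-bis(methoxymethoxy)-3-(3-methylbut-2-enyl)phenyl]-3-hydroxy-1-[4-(methoxymethoxy)-3,5-bis(3-methylbut-2-enyl)phenyl]propan-1-one (racemic), via lithium enolate 12 (not isolated)
Conditions: LiN(iPr)2 (1.05 equiv), THF, −78 °C; then 8, −78 °C; AcOH, −78 °C
Reagents that add atoms: none
Why: Directed crossed aldol addition of a preformed lithium enolate to a non-enolisable aldehyde forms the C3–C4 bond, with a cold acidic quench to prevent retro-aldol and dehydration; the new carbinol centre (flavanone C4) is formed without control, which does not matter because it is oxidised in step 12.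

Step 8
Reactants: 13 the racemic aldol
Product: 14 3-[6-bromo-2,4-bis(methoxymethoxy)-3-(3-methylbut-2-enyl)phenyl]-3-(tert-butyldimethylsilyloxy)-1-[4-(methoxymethoxy)-3,5-bis(3-methylbut-2-enyl)phenyl]propan-1-one (racemic)
Conditions: TBSOTf (1.3 equiv), 2,6-lutidine (2 equiv), CH2Cl2, −78 °C
Reagents that add atoms: tert-butyldimethylsilyl trifluoromethanesulfonate (TBSOTf), CC(C)(C)[Si](C)(C)OS(=O)(=O)C(F)(F)F
Why: Silyl triflate silylation of a hindered secondary alcohol is fast at low temperature, spares the aryl MOM acetals, and removes the β-hydroxy ketone before any base or heat is applied.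

Step 9
Reactants: 14 the racemic β-silyloxy ketone
Product: 15 (1R)-3-[6-bromo-2,4-bis(methoxymethoxy)-3-(3-methylbut-2-enyl)phenyl]-3-(tert-butyldimethylsilyloxy)-1-[4-(methoxymethoxy)-3,5-bis(3-methylbut-2-enyl)phenyl]propan-1-ol (both C3 epimers)
Conditions: (S)-Bu-CBS oxazaborolidine (20 mol %), catecholborane (1.8 equiv), toluene, −78 °C; aqueous work-up
Reagents that add atoms: none
Why: Corey–Bakshi–Shibata reduction of an aryl alkyl ketone, in which the (S)-oxazaborolidine should deliver hydride to the Si face of the carbonyl under catalyst control to set C1 (flavanone C2) as R in both C3 epimers, while catecholborane at −78 °C does not hydroborate the prenyl groups.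

Step 10
Reactants: 15 the (1R)-bromo alcohol (both C3 epimers)
Product: 16 (2R)-4-(tert-butyldimethylsilyloxy)-5,7-bis(methoxymethoxy)-2-[4-(methoxymethoxy)-3,5-bis(3-methylbut-2-enyl)phenyl]-6-(3-methylbut-2-enyl)chroman (both C4 epimers)
Conditions: Pd(OAc)2 (5 mol %), 2-(di-tert-butylphosphino)-1,1'-binaphthyl (6 mol %), Cs2CO3 (1.5 equiv), toluene, 80 °C
Reagents that add atoms: none
Why: Pd(OAc)2 is reduced in situ to zerovalent palladium, which adds oxidatively to the C8a–Br bond; Cs2CO3 then converts the C2 hydroxyl into an alkoxide bound to divalent palladium in a seven-membered chelate, and C–O reductive elimination forms O1–C8a. The closest known reaction is the palladium-catalysed intramolecular etherification of aryl bromides bearing primary or secondary alcohols to chromans with di-tert-butyl(biaryl)phosphines. Ring C closes as a six-membered ring, the tethered oxygen being joined to the aryl carbon C8a in a 6-exo sense by way of the seven-membered oxapalladacycle. No stereocentre is created: the C2–O bond is never broken, so the R configuration from step 9 is retained, and both C4 epimers cyclise. The selectivity needed is reductive elimination over β-hydride elimination of the secondary benzylic alkoxide, which the bulky electron-rich phosphine and the favourable ring size should secure. Chemo- and regioselectivity rest on the substrate, since the C2 hydroxyl is the only free OH (C4–O is silylated and could only close a four-membered ring, the phenols are MOM ethers) and the single bromine sits at C8a.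

Step 11
Reactants: 16 the (2R)-4-silyloxychroman (both C4 epimers)
Product: 17 (2R)-5,7-bis(methoxymethoxy)-2-[4-(methoxymethoxy)-3,5-bis(3-methylbut-2-enyl)phenyl]-6-(3-methylbut-2-enyl)chroman-4-ol (both C4 epimers)
Conditions: Bu4NF (1.5 equiv), THF, 0 °C → rt
Reagents that add atoms: none
Why: Fluoride-induced desilylation runs under non-acidic conditions, which the ionisation-prone C4–O bond of a 5,7-dioxygenated chroman-4-ol and the MOM ethers should tolerate.

Step 12
Reactants: 17 the (2R)-chroman-4-ol (both C4 epimers)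
Product: 18 (2R)-5,7-bis(methoxymethoxy)-2-[4-(methoxymethoxy)-3,5-bis(3-methylbut-2-enyl)phenyl]-6-(3-methylbut-2-enyl)chroman-4-one
Conditions: Dess–Martin periodinane (1.5 equiv), NaHCO3 (5 equiv), CH2Cl2, 0 °C → rt
Reagents that add atoms: none
Why: Buffered Dess–Martin oxidation converts both C4 epimers into one aryl ketone without acid or base strong enough to open ring C, so C2 stays R.

Step 13
Reactants: 18 the (2R)-tris-MOM flavanone
Product: 19 (2R)-5,7-dihydroxy-2-[4-hydroxy-3,5-bis(3-methylbut-2-enyl)phenyl]-6-(3-methylbut-2-enyl)chroman-4-one (target)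
Conditions: HCl (3 M aq), MeOH, 40 °C, monitored closely
Reagents that add atoms: none
Why: Acid-catalysed acetal exchange with methanol cleaves the three aryl MOM ethers (the C5 ether fastest, helped by the peri carbonyl) under conditions used for prenylated flavonoids, mild enough that the prenyl groups and the C2 centre should survive.

**Compound list**

1 | 5-bromoresorcinol | Oc1cc(O)cc(Br)c1 | starting material
2 | 5-bromo-2-iodobenzene-1,3-diol | Oc1cc(Br)cc(O)c1I | intermediate
3 | 5-bromo-2-iodo-1,3-bis(methoxymethoxy)benzene | COCOc1cc(Br)cc(OCOC)c1I | intermediate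
4 | 1-bromo-3-methylbut-2-ene (prenyl bromide) | CC(C)=CCBr | starting material
5 | [4-bromo-2,6-bis(methoxymethoxy)phenyl]magnesium chloride | COCOc1cc(Br)cc(OCOC)c1[Mg]Cl | intermediate
6 | 5-bromo-1,3-bis(methoxymethoxy)-2-(3-methylbut-2-enyl)benzene | COCOc1cc(Br)cc(OCOC)c1CC=C(C)C | intermediate
7 | [6-bromo-2,4-bis(methoxymethoxy)-3-(3-methylbut-2-enyl)phenyl]lithium | [Li]c1c(Br)cc(OCOC)c(CC=C(C)C)c1OCOC | intermediate
8 | 6-bromo-2,4-bis(methoxymethoxy)-3-(3-methylbut-2-enyl)benzaldehyde | O=Cc1c(Br)cc(OCOC)c(CC=C(C)C)c1OCOC | intermediate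
9 | 4-hydroxyacetophenone | CC(=O)c1ccc(O)cc1 | starting material
10 | 1-[4-hydroxy-3,5-bis(3-methylbut-2-enyl)phenyl]ethanone | CC(=O)c1cc(CC=C(C)C)c(O)c(CC=C(C)C)c1 | intermediate
11 | 1-[4-(methoxymethoxy)-3,5-bis(3-methylbut-2-enyl)phenyl]ethanone | CC(=O)c1cc(CC=C(C)C)c(OCOC)c(CC=C(C)C)c1 | intermediate
12 | lithium enolate of 11 | [Li]OC(=C)c1cc(CC=C(C)C)c(OCOC)c(CC=C(C)C)c1 | intermediate
13 | 3-[6-bromo-2,4-bis(methoxymethoxy)-3-(3-methylbut-2-enyl)phenyl]-3-hydroxy-1-[4-(methoxymethoxy)-3,5-bis(3-methylbut-2-enyl)phenyl]propan-1-one (racemic) | CC(C)=CCc1cc(C(=O)CC(O)c2c(Br)cc(OCOC)c(CC=C(C)C)c2OCOC)cc(CC=C(C)C)c1OCOC | intermediate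
14 | 3-[6-bromo-2,4-bis(methoxymethoxy)-3-(3-methylbut-2-enyl)phenyl]-3-(tert-butyldimethylsilyloxy)-1-[4-(methoxymethoxy)-3,5-bis(3-methylbut-2-enyl)phenyl]propan-1-one (racemic) | CC(C)=CCc1cc(C(=O)CC(O[Si](C)(C)C(C)(C)C)c2c(Br)cc(OCOC)c(CC=C(C)C)c2OCOC)cc(CC=C(C)C)c1OCOC | intermediate
15 | (1R)-3-[6-bromo-2,4-bis(methoxymethoxy)-3-(3-methylbut-2-enyl)phenyl]-3-(tert-butyldimethylsilyloxy)-1-[4-(methoxymethoxy)-3,5-bis(3-methylbut-2-enyl)phenyl]propan-1-ol (both C3 epimers) | CC(C)=CCc1cc([C@H](O)CC(O[Si](C)(C)C(C)(C)C)c2c(Br)cc(OCOC)c(CC=C(C)C)c2OCOC)cc(CC=C(C)C)c1OCOC | intermediate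
16 | (2R)-4-(tert-butyldimethylsilyloxy)-5,7-bis(methoxymethoxy)-2-[4-(methoxymethoxy)-3,5-bis(3-methylbut-2-enyl)phenyl]-6-(3-methylbut-2-enyl)chroman (both C4 epimers) | CC(C)=CCc1cc([C@H]2CC(O[Si](C)(C)C(C)(C)C)c3c(cc(OCOC)c(CC=C(C)C)c3OCOC)O2)cc(CC=C(C)C)c1OCOC | intermediate
17 | (2R)-5,7-bis(methoxymethoxy)-2-[4-(methoxymethoxy)-3,5-bis(3-methylbut-2-enyl)phenyl]-6-(3-methylbut-2-enyl)chroman-4-ol (both C4 epimers) | CC(C)=CCc1cc([C@H]2CC(O)c3c(cc(OCOC)c(CC=C(C)C)c3OCOC)O2)cc(CC=C(C)C)c1OCOC | intermediate
18 | (2R)-5,7-bis(methoxymethoxy)-2-[4-(methoxymethoxy)-3,5-bis(3-methylbut-2-enyl)phenyl]-6-(3-methylbut-2-enyl)chroman-4-one | CC(C)=CCc1cc([C@H]2CC(=O)c3c(cc(OCOC)c(CC=C(C)C)c3OCOC)O2)cc(CC=C(C)C)c1OCOC | intermediate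
19 | (2R)-5,7-dihydroxy-2-[4-hydroxy-3,5-bis(3-methylbut-2-enyl)phenyl]-6-(3-methylbut-2-enyl)chroman-4-one | CC(C)=CCc1cc([C@H]2CC(=O)c3c(cc(O)c(CC=C(C)C)c3O)O2)cc(CC=C(C)C)c1O | target

**Step count**

Total: 13 steps. Longest linear sequence: 11 steps (steps 1–4, then 7–13); the ring B branch is steps 5–6.

**Steps most likely to fail, with fallbacks**

Step 10. The palladium alkoxide may undergo β-hydride elimination (oxidation of the C2 carbinol with loss of the bromine), or oxidative addition at the hindered, electron-rich bromide may stall. The fallback closes ring C at the other ether bond, O1–C2, by a Mitsunobu reaction with inversion. It sets out from ketone 14 and returns at chroman 16.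
- Reduction of 14 with the enantiomeric (R)-Bu-CBS oxazaborolidine and catecholborane in toluene at −78 °C should give the (1S)-bromo alcohol F1.
- Miyaura borylation (bis(pinacolato)diboron, PdCl2(dppf), KOAc, dioxane, 80 °C) should give the aryl pinacol boronate F2; the base is too weak to form the alkoxide.
- Oxidation with NaBO3·4H2O in THF/H2O at rt should give the (1S)-phenol alcohol F3.
- PPh3 and DIAD in THF at 0 °C should then displace the activated C2 oxygen by the phenol with inversion, giving (2R)-chroman 16.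

Step 13. Under acid a freed phenol may add to its neighbouring prenyl double bond (closure to a dimethylchroman), the alkenes may be hydrated, or ring C may open and erode C2. The fallback avoids Brønsted acid. It sets out from 18 and returns at 19.
- TESOTf and 2,2'-bipyridyl in CH2Cl2 at 0 °C should convert the three aryl MOM ethers directly into aryl triethylsilyl ethers, giving the tris(triethylsilyl) flavanone F4.
- Buffered fluoride (Bu4NF/AcOH, THF, 0 °C) should then release target 19 under near-neutral conditions.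

Step 5. O-alkylation may compete, the second C-alkylation may stay incomplete, and the phenoxide may be over-alkylated with dearomatisation. The fallback installs both prenyl groups by cross-coupling. It sets out from 9 and returns at 11, bypassing 10.
- Ring bromination of 9 (Br2, 2.1 equiv, AcOH, rt) should give 1-(3,5-dibromo-4-hydroxyphenyl)ethanone F5.
- MOMCl and i-Pr2NEt in CH2Cl2 should give 1-[3,5-dibromo-4-(methoxymethoxy)phenyl]ethanone F6.
- Double Stille coupling with tributyl(3-methylbut-2-enyl)stannane (Pd(PPh3)4, DMF, 90 °C) should give ketone 11.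

**Further compounds**

F1 | step 10 | (1S)-3-[6-bromo-2,4-bis(methoxymethoxy)-3-(3-methylbut-2-enyl)phenyl]-3-(tert-butyldimethylsilyloxy)-1-[4-(methoxymethoxy)-3,5-bis(3-methylbut-2-enyl)phenyl]propan-1-ol (both C3 epimers) | CC(C)=CCc1cc([C@@H](O)CC(O[Si](C)(C)C(C)(C)C)c2c(Br)cc(OCOC)c(CC=C(C)C)c2OCOC)cc(CC=C(C)C)c1OCOC
F2 | step 10 | (1S)-3-(tert-butyldimethylsilyloxy)-3-[2,4-bis(methoxymethoxy)-3-(3-methylbut-2-enyl)-6-(4,4,5,5-tetramethyl-1,3,2-dioxaborolan-2-yl)phenyl]-1-[4-(methoxymethoxy)-3,5-bis(3-methylbut-2-enyl)phenyl]propan-1-ol (both C3 epimers) | CC(C)=CCc1cc([C@@H](O)CC(O[Si](C)(C)C(C)(C)C)c2c(B3OC(C)(C)C(C)(C)O3)cc(OCOC)c(CC=C(C)C)c2OCOC)cc(CC=C(C)C)c1OCOC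
F3 | step 10 | (1S)-3-(tert-butyldimethylsilyloxy)-3-[6-hydroxy-2,4-bis(methoxymethoxy)-3-(3-methylbut-2-enyl)phenyl]-1-[4-(methoxymethoxy)-3,5-bis(3-methylbut-2-enyl)phenyl]propan-1-ol (both C3 epimers) | CC(C)=CCc1cc([C@@H](O)CC(O[Si](C)(C)C(C)(C)C)c2c(O)cc(OCOC)c(CC=C(C)C)c2OCOC)cc(CC=C(C)C)c1OCOC
F4 | step 13 | (2R)-5,7-bis(triethylsilyloxy)-2-[4-(triethylsilyloxy)-3,5-bis(3-methylbut-2-enyl)phenyl]-6-(3-methylbut-2-enyl)chroman-4-one | CC(C)=CCc1cc([C@H]2CC(=O)c3c(cc(O[Si](CC)(CC)CC)c(CC=C(C)C)c3O[Si](CC)(CC)CC)O2)cc(CC=C(C)C)c1O[Si](CC)(CC)CC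
F5 | step 5 | 1-(3,5-dibromo-4-hydroxyphenyl)ethanone | CC(=O)c1cc(Br)c(O)c(Br)c1
F6 | step 5 | 1-[3,5-dibromo-4-(methoxymethoxy)phenyl]ethanone | CC(=O)c1cc(Br)c(OCOC)c(Br)c1
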